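# Proposed total synthesis of CNP0185847.4 by palladium-catalysed C2–C3 ring closure of a Baylis–Hillman carbonate

## The problem

The target is a germacrane-type ten-membered carbocycle (C1–C10) in which almost every ring atom is functionalised: a trisubstituted epoxide spans C1–C10 with the acetoxymethyl C15 on C1, C4=C5–C6=O is a ring-cis (Z) α-methyl enone, and C8 is the spiro carbon of a second epoxide whose exocyclic carbon C11 carries C13H3 and the acetoxymethyl C12. A synthesis has to close this medium ring without losing two geometries that are easily lost: the less stable (Z)-enone and the tetrasubstituted C8=C11 alkene from which the spiro-epoxide must come. All four stereocentres (1R, 8S, 10R, 11S) are epoxide carbons. Within each epoxide the relative configuration follows from alkene geometry (C2 cis to C9 across C1=C10, C12 cis to C9 across C8=C11), but the two epoxides are separated by the C9 methylene in a flexible ring, so neither can be trusted to direct the other. Both alkenes become 2-substituted primary allylic alcohols once C15-OH and C12-OH are free, which invites hydroxyl-directed asymmetric epoxidation; the two faces required correspond to enantiomeric tartrates, so the hydroxyls must be released one after the other. Several features will not survive rough treatment: the β,γ-epoxy ketone C6/C8 (E1cB opening), the tetrasubstituted epoxide (acid), the (Z)-enone (base, nucleophiles), any (Z)-γ-hydroxy enone (it closes to a furan), and every β,γ-unsaturated carbonyl intermediate that could slip into conjugation and erase C8=C11. The feature that makes the key step possible is that C15–C1(=C10)–C2 is the skeleton of a transposed Baylis–Hillman adduct, a 2-(alkoxycarbonyl)allyl unit after ionisation, while C3 is the γ-carbon of the C6 enone; the C2–C3 bond therefore joins a natural allyl electrophile to a natural vinylogous carbanion that needs only a removable acidifying group at C3.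

## Retrosynthesis

**Epoxides and acetates (35 ⇒ 29).** The last bonds cut are the four C–O bonds of the two oxiranes and the two acetate linkages, which leads back to the triene diol 29. Oxygen is to be delivered by titanium–tartrate catalysis from the neighbouring primary hydroxyl, because each alkene is then a 2-substituted allylic alcohol of fixed geometry and syn addition turns that geometry into the relative configuration of each epoxide. The shortcut of epoxidising a diene diol once is closed: the (1R,10R) and (8S,11S) faces answer to enantiomeric tartrates, and a peracid would attack the tetrasubstituted alkene first and without facial control. C15-OH is therefore used first (29 → 30) while C12 stays a silyl ether; C12-OH is released only in 33 for the second epoxidation (34) and final acetylation (35). In between, C15 is acetylated selectively (31) and C6 is returned to the ketone (32). The reason is that a C6 hydroxyl would sit within reach of C11 of the new tetrasubstituted epoxide, and the electron-rich C4=C5 alkene of 30 and 31 could add across the ring to the C1–C10 epoxide; the enone does neither. Compound 29 carries no stereocentre that matters and three alkenes of defined geometry.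

**C3–S and the oxidation levels (29 ⇒ 27).** Compound 29 is traced to the keto ester sulfone 27: C3–H replaces C3–SO2Ph, and C6-OH and C15-OH stand for the ketone and the ester. The order of the forward steps follows from mechanism. Reductive cleavage of the sulfone in 27 itself would pass through a C6 dienolate that protonates at C5 and leaves the alkene at C3=C4. The carbonyls are therefore reduced first (28), and the now plain allylic sulfone is exchanged for hydride on palladium, a process that attacks the less substituted allyl terminus and keeps the trisubstituted alkene in place. The later re-oxidation at C6 is accepted because the ester has to be reduced to C15-OH in any case.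

**C2–C3, the ring-closing cut (27 ⇒ 25).** The ring is opened between C2 and C3 to the Baylis–Hillman tert-butyl carbonate 25. Cuts at C5–C6 or C6–C7 would create the labile enone during ring closure, and cuts at C7–C8 or C8–C9 would place an allyl-metal at the tetrasubstituted alkene. C2–C3 lies between two methylenes, far from C8=C11, and is the one ring bond whose ends are a 2-(methoxycarbonyl)allyl electrophile and a sulfonyl-stabilised vinylogous carbanion. Compound 25 is an open chain whose only stereocentre (C10, racemic) disappears on ionisation. The forward reaction must ionise only the carbonate, attack from C3 and at C2, form the (E)-enoate (the ring-cis C1=C10), and leave the (Z)-enone and C8=C11 untouched.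

**C1–C10 and the timing of the enone (25 ⇒ 19 + 20).** The carbonate 25 comes from the Baylis–Hillman-type alcohol 22 (via 23 and 24), and 22 from aldehyde 19 and methyl propiolate 20 by C1–C10 bond formation. The amine-catalysed reaction with an acrylate is set aside: 19 is a β,γ-unsaturated aldehyde, and a tertiary amine acting for days would conjugate it and destroy C8=C11. The α-aluminoacrylate 21 gives the same adduct without base. The (Z)-enone is unveiled last (24 → 25) and the sulfone is already in place. A free C3 hydroxyl next to a (Z)-enone would form a furan, and the enone would not tolerate the earlier steps.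

**C8–C9 and the tetrasubstituted alkene (19 ⇒ 12 + 13).** Aldehyde 19 is simplified through 17, 16, 15 and 14 to the enol triflate 12 and the acetal-bearing zinc reagent 13. Cutting C8–C9 lets the alkene geometry be set by a chelated β-keto ester enolate rather than by olefination of a ketone flanked by two nearly identical methylenes. In the (Z)-triflate the oxygen is cis to the ester, so the incoming C9 arm ends cis to C12 and the C7 arm cis to C13, exactly as the spiro-epoxide requires. The arm arrives as a dioxolane, which later gives the C10 aldehyde in one non-acidic step. The coupling is asked to proceed with retention on a tetrasubstituted, electron-poor alkenyl triflate.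

**C6–C7 (12 ⇒ 6 + 7).** The β-keto ester behind 12 (10, from 9) is cut between C6 and C7 into the (Z)-enal 6 and ethyl 2-methylacetoacetate 7, whose dianion 8 reacts at its terminal carbon. This brings in C11, C12, C13, C8 and C7 from a commodity chemical, creates the C6 oxygen in the same step, and leaves the β-keto ester ready for triflation. The addition must be 1,2 and must not isomerise the enal.

**C5–C6 and C3–S (6 ⇒ 1).** Enal 6 is reduced to but-2-yn-1-ol 1 through iodide 3 and sulfide 4. Directed hydroalumination–iodination fixes the trisubstituted (Z) geometry (C3 cis to the future C6) in the first step. Sulfur is introduced as the sulfide because a sulfone would not survive the alkenyllithium 5 or the dianion 8, and a protected C3 oxygen would cost three later steps and pass near the furan-forming hydroxy enone.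

## Roads not taken

Alternative 1: The cut is at C11–C13 and C8–C9. A three-component assembly joins the alkynol A1, a methyl Grignard reagent and the allylic bromide A2 to the open chain A3, which holds all fifteen skeletal carbons; the ring would be closed later at C5–C6 from the alkenyl iodide. In the forward key step MeMgBr with catalytic CuI adds methyl to C11 anti to magnesium at C8 within a five-membered alkoxide chelate, and the alkenylmagnesium is allylated in the same flask. Its merits are real. The geometry of C8=C11 is a direct consequence of anti addition, the step is highly convergent, and the three primary oxygens emerge already differentiated. In this respect it is better than the chosen plan, which needs a triflation and a coupling and relies on a chelated enolate. Its weak points are these: methyl is the slowest group to transfer in this carbometalation of internal alkynols; the chelated alkenylmagnesium is a sluggish nucleophile; allylation of A2 can go SN2 or SN2′ and so move or scramble C1=C10; and A2 carries an alkenyl iodide that must survive magnesium and copper. Above all, the ring is not addressed: closure is deferred to an addition at C5–C6 that needs a β,γ-unsaturated aldehyde on a long chain and a later oxidation. Against the more direct alkene synthesis the chosen plan sets a ring closure designed into the carbon skeleton, between two stabilised partners, under neutral conditions, at a bond remote from both sensitive alkenes.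

Alternative 2: The cut is at C6–C7 by a [3,3] shift. Heating the eight-membered 2-methylene cyclic ether A4 would form C6–C7, turn the C8 enol ether into a ketone and expand the ring to the ten-membered dienone A5. Ring formation here is unimolecular, needs no dilution and fixes the ring-cis C4=C5 through the cyclic transition state; C1=C10 is already locked cis in the eight-membered ring. As a ring-forming event this is more reliable than any cyclisation of an open chain, the chosen one included. The weakness lies after the key step. The C8 ketone of A5 must be converted into the tetrasubstituted C8=C11 alkene with C12 cis to C9, and the two flanking methylenes C7 and C9 offer an olefination reagent nothing to distinguish them. The ketone is also enolisable toward C9, next to C1=C10, and the C6 oxygen enters as an ether that must still be oxidised. The synthesis of A4 (medium-ring lactone, methylenation, a defined enol ether side chain) is long in itself. The chosen plan sets against the better ring closure the fact that C8=C11 is fixed in open-chain, chelate-controlled chemistry before the ring exists, the point at which alternative 2 has no answer.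

Alternative 3: The cut is at both C5–C6 and C6–C7, with carbon monoxide as C6. Under CO, Pd(PPh3)4 would join the C7 allylic chloride and the C5 (Z)-alkenylstannane of A6 and close the ring to the trienone A7. In redox and protecting-group economy this is better than the chosen plan: the ketone arrives at the right oxidation level, there is no activating group to remove, C15 and C12 are already distinguished by their silyl groups, and A7 corresponds to what the present route reaches only at 29 and then has to re-oxidise at C6. The objections are mechanistic. The allylpalladium formed from the C7 chloride spans C7–C8–C11, so it contains the tetrasubstituted alkene whose geometry must not change; η3–η1–η3 isomerisation or attack at C11 would scramble it. Direct coupling without CO insertion leads to a nine-membered ring and competes when CO is scarce, while much CO slows oxidative addition. The β,γ-unsaturated acylpalladium can lose CO or conjugate. The closure is a three-component event at high dilution with stoichiometric tin. The chosen plan sets against the shorter endgame an allylpalladium built at the C1/C2/C10 end, away from C8=C11, a nucleophile generated stoichiometrically by the leaving group itself, and a regiochemical outcome (attack at C2, (E)-enoate) that follows the established behaviour of Baylis–Hillman carbonates.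

Key step: step 16

Remarks on the chemistry:
- Locants C1–C15 are those of "The problem" and are also used for the corresponding atoms of open-chain intermediates.
- Compounds 9–28 are racemic (diastereomer mixtures where two temporary stereocentres are present) and are drawn without descriptors at these centres; all of them are erased by steps 15–21. Enantiocontrol begins in step 19.
- The zinc reagent 13 is assumed to be bought as its THF solution.

## Route

Step 1
Reactants: 1 but-2-yn-1-ol
Product: 3 (2Z)-3-iodobut-2-en-1-ol, via cyclic sodium alkenylalanate 2 (not isolated)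
Conditions: NaAlH2(OCH2CH2OMe)2, THF, 0 °C → rt; EtOAc; I2, −78 → 0 °C
Reagents that add atoms: iodine, SMILES II
Why: Directed trans-hydroalumination of the propargylic alkoxide places hydride on the proximal and aluminium on the distal alkyne carbon within a five-membered alanate, and iodinolysis with retention gives the (Z)-iodoalkenol in which iodine (the future C6 position) is cis to the CH2O carbon (C3).

Step 2
Reactants: 3 (2Z)-3-iodobut-2-en-1-ol
Product: 4 [(2Z)-3-iodobut-2-en-1-yl]sulfanylbenzene
Conditions: PhSSPh, n-Bu3P, THF, 0 °C → rt
Reagents that add atoms: diphenyl disulfide, SMILES c1ccc(SSc2ccccc2)cc1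
Why: Phosphine-mediated sulfenylation of a primary allylic alcohol (oxyphosphonium formation, then SN2 displacement by thiolate) keeps alkene position and geometry. Sulfur enters as the sulfide because a sulfone would not survive the organolithium and dianion steps that follow.

Step 3
Reactants: 4 [(2Z)-3-iodobut-2-en-1-yl]sulfanylbenzene
Product: 6 (2Z)-2-methyl-4-(phenylsulfanyl)but-2-enal, via alkenyllithium 5 (not isolated)
Conditions: t-BuLi (2.1 equiv), Et2O, −78 °C; DMF, −78 → 0 °C; aq NH4Cl
Reagents that add atoms: N,N-dimethylformamide, SMILES CN(C)C=O
Why: Iodine–lithium exchange is faster than any attack on the allylic sulfide at −78 °C and proceeds with retention, and formylation puts the aldehyde carbon (C6) cis to C3. The enal is used at once to avoid drift to the (E)-isomer.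

Step 4
Reactants: 7 ethyl 2-methyl-3-oxobutanoate; 6 (2Z)-2-methyl-4-(phenylsulfanyl)but-2-enal
Product: 9 ethyl (6Z)-5-hydroxy-2,6-dimethyl-3-oxo-8-(phenylsulfanyl)oct-6-enoate, via acetoacetate dianion 8 (not isolated)
Conditions: 7, NaH, THF, 0 °C; n-BuLi, 0 °C; then 6, −78 °C; aq NH4Cl
Reagents that add atoms: none
Why: This is the γ-aldol addition of an acetoacetate dianion: the more basic terminal carbanion adds 1,2 to the enal, forming C6–C7 and leaving the β-keto ester intact. The two new stereocentres (C6, C11) are temporary, so the diastereomer mixture is carried on.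

Step 5
Reactants: 9 ethyl (6Z)-5-hydroxy-2,6-dimethyl-3-oxo-8-(phenylsulfanyl)oct-6-enoate
Product: 10 ethyl (6Z)-2,6-dimethyl-3-oxo-8-(phenylsulfanyl)-5-(triethylsilyloxy)oct-6-enoate
Conditions: Et3SiCl, imidazole, CH2Cl2, 0 °C
Reagents that add atoms: chlorotriethylsilane, SMILES CC[Si](Cl)(CC)CC
Why: Routine silylation of a secondary alcohol blocks C6-OH, which would otherwise lactonise onto the ester or dehydrate. The triethylsilyl group can later be removed beside a tert-butyldimethylsilyl ether.

Step 6
Reactants: 10 ethyl (6Z)-2,6-dimethyl-3-oxo-8-(phenylsulfanyl)-5-(triethylsilyloxy)oct-6-enoate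
Product: 12 ethyl (2Z,6Z)-2,6-dimethyl-8-(phenylsulfanyl)-5-(triethylsilyloxy)-3-(trifluoromethylsulfonyloxy)octa-2,6-dienoate, via chelated sodium enolate 11 (not isolated)
Conditions: NaH, Et2O, 0 °C; Tf2O, −78 → 0 °C
Reagents that add atoms: trifluoromethanesulfonic anhydride, SMILES O=S(=O)(OS(=O)(=O)C(F)(F)F)C(F)(F)F
Why: Deprotonation occurs only at the doubly activated C11, so the β-silyloxy group at C6 cannot be eliminated. O-Sulfonylation of the sodium chelate, in which enolate oxygen and ester carbonyl are held cis, gives the (Z)-enol triflate and so fixes C7 cis to the C13 methyl.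

Step 7
Reactants: 12 ethyl (2Z,6Z)-2,6-dimethyl-8-(phenylsulfanyl)-5-(triethylsilyloxy)-3-(trifluoromethylsulfonyloxy)octa-2,6-dienoate; 13 (1,3-dioxolan-2-ylmethyl)zinc bromide
Product: 14 ethyl (2Z,6Z)-3-(1,3-dioxolan-2-ylmethyl)-2,6-dimethyl-8-(phenylsulfanyl)-5-(triethylsilyloxy)octa-2,6-dienoate
Conditions: PdCl2(dppf)·CH2Cl2 (5 mol%), THF, 50 °C
Reagents that add atoms: none
Why: In this Negishi coupling of an alkylzinc halide with an electron-poor alkenyl triflate, oxidative addition and reductive elimination proceed with retention. The C9–C10 arm therefore takes the place of the triflate, cis to the ester, and the C8=C11 geometry of the target is set; the chelating ligand suppresses β-hydride elimination.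

Step 8
Reactants: 14 ethyl (2Z,6Z)-3-(1,3-dioxolan-2-ylmethyl)-2,6-dimethyl-8-(phenylsulfanyl)-5-(triethylsilyloxy)octa-2,6-dienoate
Product: 15 ethyl (2Z,6Z)-3-(1,3-dioxolan-2-ylmethyl)-2,6-dimethyl-8-(phenylsulfonyl)-5-(triethylsilyloxy)octa-2,6-dienoate
Conditions: (NH4)6Mo7O24·4H2O (10 mol%), 30% H2O2, EtOH, 0 °C
Reagents that add atoms: hydrogen peroxide, SMILES OO
Why: Molybdate-catalysed peroxide oxidation takes a sulfide to the sulfone without epoxidising alkenes, here an inductively deactivated trisubstituted alkene and a tetrasubstituted enoate. It is run cold so that the intermediate allylic sulfoxide is oxidised before it can equilibrate by [2,3]-shift (Mislow–Evans) and endanger the C4=C5 geometry.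

Step 9
Reactants: 15 ethyl (2Z,6Z)-3-(1,3-dioxolan-2-ylmethyl)-2,6-dimethyl-8-(phenylsulfonyl)-5-(triethylsilyloxy)octa-2,6-dienoate
Product: 16 (2Z,6Z)-3-(1,3-dioxolan-2-ylmethyl)-2,6-dimethyl-8-(phenylsulfonyl)-5-(triethylsilyloxy)octa-2,6-dien-1-ol
Conditions: iBu2AlH, CH2Cl2, −78 → 0 °C; Rochelle salt
Reagents that add atoms: none
Why: 1,2-Reduction of the enoate by the aluminium hydride gives the C12 allylic alcohol; sulfone, acetal and silyl ether are inert at low temperature.

Step 10
Reactants: 16 (2Z,6Z)-3-(1,3-dioxolan-2-ylmethyl)-2,6-dimethyl-8-(phenylsulfonyl)-5-(triethylsilyloxy)octa-2,6-dien-1-ol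
Product: 17 tert-butyl(dimethyl)silyl ether of 16 at C12-OH
Conditions: t-BuMe2SiCl, imidazole, CH2Cl2, 0 °C → rt
Reagents that add atoms: tert-butylchlorodimethylsilane, SMILES CC(C)(C)[Si](C)(C)Cl
Why: Routine silylation of the primary allylic alcohol; this ether has to last until step 22, so the more robust silyl group is used here.

Step 11
Reactants: 17 tert-butyl(dimethyl)silyl ether of 16 at C12-OH
Product: 19 (3Z,6Z)-3-[1-(tert-butyldimethylsilyloxy)propan-2-ylidene]-6-methyl-8-(phenylsulfonyl)-5-(triethylsilyloxy)oct-6-enal, via collidinium acetal salt 18 (not isolated)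
Conditions: Et3SiOTf, 2,4,6-collidine, CH2Cl2, 0 °C; then H2O
Reagents that add atoms: water, SMILES O
Why: Silyl triflate–collidine cleavage of an aldehyde acetal opens the dioxolane to a collidinium salt that water hydrolyses to the aldehyde under conditions that are neither acidic nor basic. The β,γ-unsaturated aldehyde is therefore not conjugated and both silyl ethers survive; 19 is used without storage.

Step 12
Reactants: 19 (3Z,6Z)-3-[1-(tert-butyldimethylsilyloxy)propan-2-ylidene]-6-methyl-8-(phenylsulfonyl)-5-(triethylsilyloxy)oct-6-enal; 20 methyl prop-2-ynoate
Product: 22 methyl 5-[1-(tert-butyldimethylsilyloxy)propan-2-ylidene]-3-hydroxy-8-methyl-2-methylidene-10-(phenylsulfonyl)-7-(triethylsilyloxy)dec-8-enoate (8Z; silyloxymethyl cis to chain C4), via α-aluminoacrylate 21 (not isolated)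
Conditions: 20, iBu2AlH, N-methylmorpholine N-oxide, THF, 0 °C; then 19, 0 °C → rt
Reagents that add atoms: none
Why: Hydroalumination of the propiolate gives an α-aluminoacrylate, a vinyl-metal equivalent of the Baylis–Hillman zwitterion, which adds 1,2 to the aldehyde to form C1–C10 and the α-methylene-β-hydroxy ester directly. This known amine-free variant is chosen because a tertiary amine acting for days would move C8=C11 of a β,γ-unsaturated aldehyde into conjugation. The new C10 centre is racemic and temporary.

Step 13
Reactants: 22 methyl 5-[1-(tert-butyldimethylsilyloxy)propan-2-ylidene]-3-hydroxy-8-methyl-2-methylidene-10-(phenylsulfonyl)-7-(triethylsilyloxy)dec-8-enoate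
Product: 23 tert-butyl carbonate of 22 at the C10 hydroxyl (chain C3)
Conditions: Boc2O, DMAP (10 mol%), CH2Cl2, 0 °C
Reagents that add atoms: di-tert-butyl dicarbonate, SMILES CC(C)(C)OC(=O)OC(=O)OC(C)(C)C
Why: Acylation of the secondary allylic alcohol is the usual preparation of Baylis–Hillman tert-butyl carbonates. The carbonate is both the leaving group and the internal source of tert-butoxide for step 16.

Step 14
Reactants: 23 tert-butyl carbonate of 22 at the C10 hydroxyl
Product: 24 C6 alcohol: 23 without its triethylsilyl group (chain C7 hydroxyl)
Conditions: HF·pyridine, pyridine, THF, 0 °C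
Reagents that add atoms: none
Why: Buffered fluoride removes the secondary triethylsilyl ether much faster than the primary tert-butyldimethylsilyl ether and leaves carbonate and acrylate untouched. Because C3 already carries the sulfone, no free C3 hydroxyl can ever face the future enone.

Step 15
Reactants: 24 C6 alcohol
Product: 25 methyl 3-[(tert-butoxycarbonyl)oxy]-5-[1-(tert-butyldimethylsilyloxy)propan-2-ylidene]-8-methyl-2-methylidene-7-oxo-10-(phenylsulfonyl)dec-8-enoate (8Z; silyloxymethyl cis to chain C4; racemic)
Conditions: Dess–Martin periodinane, NaHCO3, CH2Cl2, 0 °C → rt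
Reagents that add atoms: none
Why: Buffered Dess–Martin oxidation of the allylic alcohol gives the (Z)-enone without acid or base that would isomerise it or conjugate C8=C11. The sensitive γ-sulfonyl (Z)-enone is thus made only in the step before its use.

Step 16
Reactants: 25 Baylis–Hillman tert-butyl carbonate carrying the γ-phenylsulfonyl (Z)-enone
Product: 27 methyl 4-[1-(tert-butyldimethylsilyloxy)propan-2-ylidene]-7-methyl-6-oxo-9-(phenylsulfonyl)cyclodeca-1,7-diene-1-carboxylate (1E,7Z; silyloxymethyl cis to ring C3; racemic; in target locants C1 ester and C3 sulfone and C6 ketone), via π-allylpalladium zwitterion 26 (not isolated)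
Conditions: Pd2(dba)3·CHCl3 (5 mol%), Ph2PCH2CH2PPh2 (12 mol%), THF, 50 °C, slow addition to 0.002 M
Reagents that add atoms: none
Why: Zerovalent palladium ionises the Baylis–Hillman carbonate with loss of CO2 to give the 2-(methoxycarbonyl)allyl complex of divalent palladium and tert-butoxide, which removes the C3 proton (acidified by the sulfone and, vinylogously, by C6=O); C3 then attacks the unsubstituted allyl terminus C2 anti to the metal and forms C2–C3. The closest known reactions are the palladium-catalysed SN2′-type alkylation of Baylis–Hillman carbonates by stabilised carbanions under base-free conditions and the Tsuji–Trost macrocyclisation of sulfonyl-stabilised carbanions. The ten-membered ring closes in the endo sense of an allyl cyclisation, the nucleophile attacking the terminus distal to the tether so that all three allyl carbons become ring members; attack at the substituted terminus C10 would give an eight-membered ring and is disfavoured sterically. The new C1=C10 bond forms as the (E)-enoate (ester trans to C9), the normal outcome for 2-(alkoxycarbonyl)allyl complexes and, being ring-cis, also the geometry the ten-membered ring prefers. The only new stereocentre, C3, is formed without control as the racemate and is erased in step 18. Selectivity for C3 over C5 or the enolate oxygen rests on the sulfone, which localises charge at C3, and on the alternatives being quaternary or eight-membered; the chelating diphosphine leaves no free phosphine to open the Lewis-base pathway to the branched isomer. Because base appears only as fast as the carbonate ionises and is consumed by the most acidic C–H, neither the (Z)-enone nor the C7 methylene next to C8=C11 meets excess base, and slow addition at high dilution suppresses oligomers.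

Step 17
Reactants: 27 ten-membered keto ester sulfone
Product: 28 9-[1-(tert-butyldimethylsilyloxy)propan-2-ylidene]-6-(hydroxymethyl)-2-methyl-4-(phenylsulfonyl)cyclodeca-2,6-dien-1-ol (2Z,6E; racemic diastereomer mixture; in target locants C6-OH and C15-OH and C3 sulfone)
Conditions: iBu2AlH, CH2Cl2, −78 °C
Reagents that add atoms: none
Why: The aluminium hydride reduces the enone and the enoate by 1,2-addition to the two allylic alcohols. Reduction before desulfonylation turns the vinylogous α-sulfonyl ketone, whose reductive cleavage would give a dienolate that protonates at C5, into a plain allylic sulfone.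

Step 18
Reactants: 28 diol sulfone
Product: 29 9-[1-(tert-butyldimethylsilyloxy)propan-2-ylidene]-6-(hydroxymethyl)-2-methylcyclodeca-2,6-dien-1-ol (2Z,6E; silyloxymethyl cis to ring C8; racemic at the carbinol C6 of the target)
Conditions: PdCl2(dppp) (5 mol%), LiBHEt3, THF, 0 °C
Reagents that add atoms: none
Why: This is the palladium-catalysed hydride substitution of an allylic sulfone: the borohydride reduces the precatalyst to zerovalent palladium, which ionises the C3 sulfone, and hydride passes from the metal to the less substituted allyl terminus C3. The reaction type is known to keep position and geometry of a trisubstituted double bond, and excess hydride at 0 °C lets hydride transfer outrun syn–anti isomerisation of the allyl complex.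

Step 19
Reactants: 29 triene diol
Product: 30 (1R,10R)-1,10-epoxide of 29 (oxirane C1–C10 with C15H2OH on C1; both C6 epimers; C4=C5 Z; C8=C11 with C12 cis to C9)
Conditions: Ti(OiPr)4, D-(−)-diethyl tartrate, t-BuOOH, 4 Å MS, CH2Cl2, −20 °C
Reagents that add atoms: tert-butyl hydroperoxide, SMILES CC(C)(C)OO
Why: In this Sharpless asymmetric epoxidation of the 2,3-disubstituted primary allylic alcohol, D-(−)-tartrate directs oxygen to the face that gives (1R,10R), and syn addition to the alkene with C2 cis to C9 sets the relative configuration. The secondary C6 alcohol (cis-substituted alkene) and the silylated C12 ether react far more slowly, and the two C6 epimers converge in step 21.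

Step 20
Reactants: 30 epoxy diol
Product: 31 C15 monoacetate of 30
Conditions: AcCl, 2,4,6-collidine, CH2Cl2, −78 °C
Reagents that add atoms: acetyl chloride, SMILES CC(=O)Cl
Why: Acetyl chloride with a hindered pyridine base at low temperature acylates the primary epoxy alcohol selectively over the secondary allylic C6 alcohol, installing the C15 acetate of the target.

Step 21
Reactants: 31 C15 monoacetate
Product: 32 (1R,10R)-epoxy (Z)-enone: 31 with C6 oxidised to the ketone
Conditions: Dess–Martin periodinane, NaHCO3, CH2Cl2, 0 °C
Reagents that add atoms: none
Why: Dess–Martin oxidation of the C6 allylic alcohol restores the (Z)-enone and merges the C6 epimers; epoxide, acetate and silyl ether are inert under the buffered conditions.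

Step 22
Reactants: 32 epoxy enone silyl ether
Product: 33 C12 allylic alcohol: 32 without its tert-butyldimethylsilyl group
Conditions: HF·pyridine, pyridine, THF, 0 °C → rt
Reagents that add atoms: none
Why: Pyridine-buffered fluoride cleaves the primary allylic silyl ether under conditions that trisubstituted epoxides, acetates and enones tolerate, and frees the hydroxyl that directs the second epoxidation.

Step 23
Reactants: 33 C12 allylic alcohol
Product: 34 (1R,8S,10R,11S)-bis-epoxide with free C12-OH
Conditions: Ti(OiPr)4, L-(+)-diethyl tartrate, t-BuOOH, 4 Å MS, CH2Cl2, −20 °C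
Reagents that add atoms: tert-butyl hydroperoxide, SMILES CC(C)(C)OO
Why: In this second Sharpless epoxidation, of the electron-rich tetrasubstituted allylic alcohol, L-(+)-tartrate (the enantiomer of the ligand of step 19) directs oxygen to the face that gives (8S,11S), and syn addition to the alkene with C12 cis to C9 sets the relative configuration of the spiro-epoxide. The enone is too electron-poor to react, and reagent control is relied on to override the distant C1–C10 epoxide.

Step 24
Reactants: 34 bis-epoxy alcohol
Product: 35 CNP0185847.4, the C12,C15-diacetate (1R,8S,10R,11S)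
Conditions: Ac2O, pyridine, DMAP (cat.), CH2Cl2, 0 °C
Reagents that add atoms: acetic anhydride, SMILES CC(=O)OC(C)=O
Why: Acetylation of the remaining primary alcohol under mild amine catalysis completes the target; short exposure at 0 °C avoids E1cB opening of the β,γ-epoxy ketone.

## Compound list

1 | but-2-yn-1-ol | CC#CCO | starting material
2 | cyclic sodium alkenylalanate from 1 (five-membered O–Al–C ring, two 2-methoxyethoxy ligands on Al) | CC1=CCO[Al-]1(OCCOC)OCCOC.[Na+] | intermediate (not isolated)
3 | (2Z)-3-iodobut-2-en-1-ol | C/C(I)=C/CO | intermediate
4 | [(2Z)-3-iodobut-2-en-1-yl]sulfanylbenzene | C/C(I)=C/CSc1ccccc1 | intermediate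
5 | [4-(phenylsulfanyl)but-2-en-2-yl]lithium, Li cis to CH2SPh | [Li]/C(C)=C\CSc1ccccc1 | intermediate (not isolated)
6 | (2Z)-2-methyl-4-(phenylsulfanyl)but-2-enal | O=C/C(C)=C\CSc1ccccc1 | intermediate
7 | ethyl 2-methyl-3-oxobutanoate (ethyl 2-methylacetoacetate) | CCOC(=O)C(C)C(C)=O | starting material
8 | lithium sodium dianion of 7 (1-ethoxy-2-methylbuta-1,3-diene-1,3-diolate) | [Li+].[Na+].C=C([O-])C(C)=C([O-])OCC | intermediate (not isolated)
9 | ethyl (6Z)-5-hydroxy-2,6-dimethyl-3-oxo-8-(phenylsulfanyl)oct-6-enoate (racemic, both diastereomers) | CCOC(=O)C(C)C(=O)CC(O)/C(C)=C\CSc1ccccc1 | intermediate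
10 | ethyl (6Z)-2,6-dimethyl-3-oxo-8-(phenylsulfanyl)-5-(triethylsilyloxy)oct-6-enoate (racemic, both diastereomers) | CCOC(=O)C(C)C(=O)CC(O[Si](CC)(CC)CC)/C(C)=C\CSc1ccccc1 | intermediate
11 | sodium (Z)-enolate of 10 (enolate oxygen cis to the ester) | CCOC(=O)/C(C)=C(\[O-])CC(O[Si](CC)(CC)CC)/C(C)=C\CSc1ccccc1.[Na+] | intermediate (not isolated)
12 | ethyl (2Z,6Z)-2,6-dimethyl-8-(phenylsulfanyl)-5-(triethylsilyloxy)-3-(trifluoromethylsulfonyloxy)octa-2,6-dienoate (racemic) | CCOC(=O)/C(C)=C(\OS(=O)(=O)C(F)(F)F)CC(O[Si](CC)(CC)CC)/C(C)=C\CSc1ccccc1 | intermediate
13 | (1,3-dioxolan-2-ylmethyl)zinc bromide | Br[Zn]CC1OCCO1 | starting material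
14 | ethyl (2Z,6Z)-3-(1,3-dioxolan-2-ylmethyl)-2,6-dimethyl-8-(phenylsulfanyl)-5-(triethylsilyloxy)octa-2,6-dienoate (racemic) | CCOC(=O)/C(C)=C(\CC1OCCO1)CC(O[Si](CC)(CC)CC)/C(C)=C\CSc1ccccc1 | intermediate
15 | ethyl (2Z,6Z)-3-(1,3-dioxolan-2-ylmethyl)-2,6-dimethyl-8-(phenylsulfonyl)-5-(triethylsilyloxy)octa-2,6-dienoate (racemic) | CCOC(=O)/C(C)=C(\CC1OCCO1)CC(O[Si](CC)(CC)CC)/C(C)=C\CS(=O)(=O)c1ccccc1 | intermediate
16 | (2Z,6Z)-3-(1,3-dioxolan-2-ylmethyl)-2,6-dimethyl-8-(phenylsulfonyl)-5-(triethylsilyloxy)octa-2,6-dien-1-ol (racemic) | OC/C(C)=C(\CC1OCCO1)CC(O[Si](CC)(CC)CC)/C(C)=C\CS(=O)(=O)c1ccccc1 | intermediate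
17 | tert-butyl(dimethyl)silyl ether of 16 at the primary (C12) hydroxyl | CC(C)(C)[Si](C)(C)OC/C(C)=C(\CC1OCCO1)CC(O[Si](CC)(CC)CC)/C(C)=C\CS(=O)(=O)c1ccccc1 | intermediate
18 | N-[1-(2-triethylsilyloxyethoxy)alkyl]-2,4,6-trimethylpyridinium triflate from ring opening of the dioxolane of 17 at C10 | Cc1cc(C)[n+](C(C/C(=C(/C)CO[Si](C)(C)C(C)(C)C)CC(O[Si](CC)(CC)CC)/C(C)=C\CS(=O)(=O)c2ccccc2)OCCO[Si](CC)(CC)CC)c(C)c1.[O-]S(=O)(=O)C(F)(F)F | intermediate (not isolated)
19 | (3Z,6Z)-3-[1-(tert-butyldimethylsilyloxy)propan-2-ylidene]-6-methyl-8-(phenylsulfonyl)-5-(triethylsilyloxy)oct-6-enal (racemic) | O=CC/C(=C(/C)CO[Si](C)(C)C(C)(C)C)CC(O[Si](CC)(CC)CC)/C(C)=C\CS(=O)(=O)c1ccccc1 | intermediate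
20 | methyl prop-2-ynoate (methyl propiolate) | C#CC(=O)OC | starting material
21 | methyl 2-[bis(2-methylpropyl)alumanyl]prop-2-enoate | C=C(C(=O)OC)[Al](CC(C)C)CC(C)C | intermediate (not isolated)
22 | methyl 5-[1-(tert-butyldimethylsilyloxy)propan-2-ylidene]-3-hydroxy-8-methyl-2-methylidene-10-(phenylsulfonyl)-7-(triethylsilyloxy)dec-8-enoate (8Z; silyloxymethyl cis to chain C4; racemic, both diastereomers) | C=C(C(=O)OC)C(O)C/C(=C(/C)CO[Si](C)(C)C(C)(C)C)CC(O[Si](CC)(CC)CC)/C(C)=C\CS(=O)(=O)c1ccccc1 | intermediate
23 | tert-butyl carbonate of 22 at the chain C3 (ring C10) hydroxyl | C=C(C(=O)OC)C(OC(=O)OC(C)(C)C)C/C(=C(/C)CO[Si](C)(C)C(C)(C)C)CC(O[Si](CC)(CC)CC)/C(C)=C\CS(=O)(=O)c1ccccc1 | intermediate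
24 | 23 with free chain C7 (ring C6) hydroxyl in place of the triethylsilyl ether | C=C(C(=O)OC)C(OC(=O)OC(C)(C)C)C/C(=C(/C)CO[Si](C)(C)C(C)(C)C)CC(O)/C(C)=C\CS(=O)(=O)c1ccccc1 | intermediate
25 | methyl 3-[(tert-butoxycarbonyl)oxy]-5-[1-(tert-butyldimethylsilyloxy)propan-2-ylidene]-8-methyl-2-methylidene-7-oxo-10-(phenylsulfonyl)dec-8-enoate (8Z; silyloxymethyl cis to chain C4; racemic) | C=C(C(=O)OC)C(OC(=O)OC(C)(C)C)C/C(=C(/C)CO[Si](C)(C)C(C)(C)C)CC(=O)/C(C)=C\CS(=O)(=O)c1ccccc1 | intermediate
26 | zwitterion of the 2-(methoxycarbonyl)allyl complex of divalent palladium (diphosphine-chelated; drawn in the η1 form at C2) and the C3 sulfonyl carbanion | COC(=O)C(C[Pd-]1[P+](c2ccccc2)(c2ccccc2)CC[P+]1(c1ccccc1)c1ccccc1)=CC/C(=C(/C)CO[Si](C)(C)C(C)(C)C)CC(=O)/C(C)=C\[CH-]S(=O)(=O)c1ccccc1 | intermediate (not isolated)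
27 | methyl 4-[1-(tert-butyldimethylsilyloxy)propan-2-ylidene]-7-methyl-6-oxo-9-(phenylsulfonyl)cyclodeca-1,7-diene-1-carboxylate (1E,7Z; silyloxymethyl cis to ring C3; racemic) | COC(=O)/C1=C/C/C(=C(/C)CO[Si](C)(C)C(C)(C)C)CC(=O)/C(C)=C\C(S(=O)(=O)c2ccccc2)C1 | intermediate
28 | 9-[1-(tert-butyldimethylsilyloxy)propan-2-ylidene]-6-(hydroxymethyl)-2-methyl-4-(phenylsulfonyl)cyclodeca-2,6-dien-1-ol (2Z,6E; racemic, both diastereomers) | OC/C1=C/C/C(=C(/C)CO[Si](C)(C)C(C)(C)C)CC(O)/C(C)=C\C(S(=O)(=O)c2ccccc2)C1 | intermediate
29 | 9-[1-(tert-butyldimethylsilyloxy)propan-2-ylidene]-6-(hydroxymethyl)-2-methylcyclodeca-2,6-dien-1-ol (2Z,6E; silyloxymethyl cis to ring C8; racemic) | OC/C1=C/C/C(=C(/C)CO[Si](C)(C)C(C)(C)C)CC(O)/C(C)=C\CC1 | intermediate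
30 | (1R,10R)-1,10-epoxide of 29: C15H2OH on C1, C6-OH (both epimers), (4Z)-alkene, C8=C11 with C12H2OSiMe2tBu cis to C9 | OC[C@]12CC/C=C(/C)C(O)C/C(=C(\C)CO[Si](C)(C)C(C)(C)C)C[C@H]1O2 | intermediate
31 | C15 acetate of 30 (both C6 epimers) | CC(=O)OC[C@]12CC/C=C(/C)C(O)C/C(=C(\C)CO[Si](C)(C)C(C)(C)C)C[C@H]1O2 | intermediate
32 | (1R,10R)-epoxy (4Z)-en-6-one with C15 acetate and C12 tert-butyldimethylsilyl ether | CC(=O)OC[C@]12CC/C=C(/C)C(=O)C/C(=C(\C)CO[Si](C)(C)C(C)(C)C)C[C@H]1O2 | intermediate
33 | (1R,10R)-epoxy (4Z)-en-6-one with C15 acetate and free C12-OH | CC(=O)OC[C@]12CC/C=C(/C)C(=O)C/C(=C(\C)CO)C[C@H]1O2 | intermediate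
34 | (1R,8S,10R,11S)-1,10:8,11-bis-epoxy (4Z)-en-6-one with C15 acetate and free C12-OH | CC(=O)OC[C@]12CC/C=C(/C)C(=O)C[C@]3(C[C@H]1O2)O[C@@]3(C)CO | intermediate
35 | CNP0185847.4: (1R,8S,10R,11S)-1,10:8,11-bis-epoxy (4Z)-en-6-one C12,C15-diacetate | CC(=O)OC[C@]12CC/C=C(/C)C(=O)C[C@]3(C[C@H]1O2)O[C@@]3(C)COC(C)=O | target

## Step count and least certain steps

Total step count: 24. Longest linear sequence: 24 steps (1 → 35); 7, 13 and 20 are bought and enter at steps 4, 7 and 12.

**Step 16 (key step).** The most likely failures are intermolecular alkylation outrunning a slow ten-membered closure, loss of regiocontrol (bond formation through C5 or the enolate oxygen, or at the substituted allyl terminus C10), and geometric drift of the delocalised C3–C5 anion, whose C4–C5 bond order falls on deprotonation. Fallback, forming the same bond without palladium: it sets out from 22. Bromination with allylic transposition (N-bromosuccinimide, Me2S, CH2Cl2, 0 °C) gives the primary allylic bromide F1, a (2Z)-2-(bromomethyl)enoate in which the enoate geometry is already fixed. HF·pyridine gives the C6 alcohol F2 and Dess–Martin oxidation the bromo keto sulfone F3. Cs2CO3 in MeCN at high dilution then closes C2–C3 by intramolecular SN2 alkylation of the sulfonyl-stabilised carbanion, and the route is rejoined at 27.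

**Step 18.** The risks are loss of the ring-cis C4=C5 geometry through syn–anti interconversion of the allylpalladium before hydride transfer, hydride delivery to C5 with transposition of the double bond, and over-reduction by the borohydride. Fallback, in which the sulfone is removed before the carbonyls are reduced: it sets out from 27. SmI2 in THF/MeOH at −78 °C cleaves the vinylogous α-sulfonyl ketone and, by protonation of the dienolate at C5, should give the deconjugated β,γ-unsaturated ketone F4. Brief treatment with DBU returns the alkene to conjugation as the ring-cis enone keto ester F5, and iBu2AlH reduces both carbonyls, rejoining the route at 29.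

**Step 12.** The β,γ-unsaturated aldehyde may enolise or slip into conjugation on the Lewis-acidic aluminium reagent before C–C bond formation, which would erase C8=C11; addition may also be slow at the hindered aldehyde. Fallback, an aldol–elimination route to the same adduct: it sets out from 19. The lithium enolate of methyl 3-(phenylselanyl)propanoate (LiN(iPr)2, THF, −78 °C) adds to give the β-hydroxy α-(phenylselanylmethyl) ester F6; oxidation with H2O2 and pyridine at 0 °C and syn-elimination of the selenoxide toward the only β-hydrogen then gives the α-methylene ester, rejoining the route at 22.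

**Step 19.** The racemic C6 carbinol may erode facial selectivity in its mismatched enantiomer, the C6 hydroxyl may direct oxidant to a second alkene, and the electron-rich C4=C5 alkene may add across the ring to the titanium-activated epoxide. Fallback, in which the C6 ketone is restored before the epoxidation: it sets out from 29. MnO2 oxidises both allylic alcohols to the keto enal F7. NaBH4 in EtOH/CH2Cl2 at −78 °C reduces only the aldehyde to the hydroxy enone F8. Sharpless epoxidation with D-(−)-diethyl tartrate gives the (1R,10R)-epoxy hydroxy enone F9, and Ac2O/pyridine acetylates C15-OH, rejoining the route at 32. The cost is one extra step.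

**Step 23.** The distant C1–C10 epoxide and the ring conformation may oppose the tartrate (mismatched double stereodifferentiation), and the tetrasubstituted epoxy alcohol may open on the Lewis-acidic titanium or by E1cB at the β,γ-epoxy ketone during work-up. Fallback, a catalyst-controlled dioxirane epoxidation that needs neither titanium nor hydroxyl direction: it sets out from 33 and uses the fructose-derived chiral ketone (the enantiomer, from D- or L-fructose, chosen by the spiro transition-state model for the required face) with KHSO5 as its triple salt in buffered MeCN/water at pH 8 and 0 °C. The electron-rich tetrasubstituted alkene reacts in preference to the enone, and the route is rejoined at 34. No new compound is made (F0).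

Further compounds

F1 | step 16 | methyl (2Z)-2-(bromomethyl)enoate from 22 by allylic transposition (C6 triethylsilyl ether, C3 sulfone, C12 silyl ether) | COC(=O)/C(CBr)=C/C/C(=C(/C)CO[Si](C)(C)C(C)(C)C)CC(O[Si](CC)(CC)CC)/C(C)=C\CS(=O)(=O)c1ccccc1
F2 | step 16 | C6 alcohol of F1 | COC(=O)/C(CBr)=C/C/C(=C(/C)CO[Si](C)(C)C(C)(C)C)CC(O)/C(C)=C\CS(=O)(=O)c1ccccc1
F3 | step 16 | bromo keto sulfone (C6 ketone of F2) | COC(=O)/C(CBr)=C/C/C(=C(/C)CO[Si](C)(C)C(C)(C)C)CC(=O)/C(C)=C\CS(=O)(=O)c1ccccc1
F4 | step 18 | deconjugated keto ester: 27 without sulfone, ring-cis C3=C4 alkene, C5-H (racemic) | COC(=O)/C1=C/C/C(=C(/C)CO[Si](C)(C)C(C)(C)C)CC(=O)C(C)/C=C\C1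
F5 | step 18 | conjugated keto ester: 27 with H in place of the sulfone | COC(=O)/C1=C/C/C(=C(/C)CO[Si](C)(C)C(C)(C)C)CC(=O)/C(C)=C\CC1
F6 | step 12 | methyl 3-hydroxy-2-[(phenylselanyl)methyl] ester from aldol addition to 19 (racemic, diastereomer mixture) | COC(=O)C(C[Se]c1ccccc1)C(O)C/C(=C(/C)CO[Si](C)(C)C(C)(C)C)CC(O[Si](CC)(CC)CC)/C(C)=C\CS(=O)(=O)c1ccccc1
F7 | step 19 | keto enal: 29 with C6 ketone and C15 aldehyde | O=C/C1=C/C/C(=C(/C)CO[Si](C)(C)C(C)(C)C)CC(=O)/C(C)=C\CC1
F8 | step 19 | hydroxy enone: 29 with C6 ketone and C15-OH | OC/C1=C/C/C(=C(/C)CO[Si](C)(C)C(C)(C)C)CC(=O)/C(C)=C\CC1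
F9 | step 19 | (1R,10R)-epoxy hydroxy enone: 32 with free C15-OH | OC[C@]12CC/C=C(/C)C(=O)C/C(=C(\C)CO[Si](C)(C)C(C)(C)C)C[C@H]1O2
F0 | step 23 | none | none
A1 | alternative 1 | 5-(4-methoxybenzyloxy)pent-2-yn-1-ol | OCC#CCCOCc1ccc(OC)cc1
A2 | alternative 1 | (2E,6Z)-1-bromo-7-iodo-3-(triethylsilyloxymethyl)octa-2,6-diene | BrC/C=C(CO[Si](CC)(CC)CC)\CC/C=C(/C)I
A3 | alternative 1 | open C15 chain: C12 alcohol, C8=C11 with C12 cis to C9, C6 4-methoxybenzyl ether, C15 triethylsilyl ether, C5 (Z)-alkenyl iodide | OC/C(C)=C(/CCOCc1ccc(OC)cc1)C/C=C(CO[Si](CC)(CC)CC)\CC/C=C(/C)I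
A4 | alternative 2 | 8-[1-(4-methoxybenzyloxy)prop-1-en-2-yl]-2-methylidene-5-(triethylsilyloxymethyl)-3,6,7,8-tetrahydro-2H-oxocine (ring alkene cis; enol ether drawn E; either C8 enantiomer, since the centre it relays to C6 is later oxidised) | C=C1C/C=C(CO[Si](CC)(CC)CC)\CCC(O1)/C(C)=C/OCc1ccc(OC)cc1
A5 | alternative 2 | ten-membered dienone: C8 ketone, (6R)-4-methoxybenzyl ether, ring-cis C4=C5 and C1=C10, C15 triethylsilyl ether | O=C1C[C@@H](OCc2ccc(OC)cc2)/C(C)=C\CC/C(CO[Si](CC)(CC)CC)=C\C1
A6 | alternative 3 | open chain with C7 allylic chloride and C5 (Z)-alkenyl tributylstannane (C15 triethylsilyl and C12 tert-butyldimethylsilyl ethers) | ClC/C(=C(\C)CO[Si](C)(C)C(C)(C)C)C/C=C(CO[Si](CC)(CC)CC)\CC/C=C(/C)[Sn](CCCC)(CCCC)CCCC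
A7 | alternative 3 | cyclodecatrienone with C6 ketone, C15 triethylsilyl ether and C12 tert-butyldimethylsilyl ether | CC[Si](CC)(CC)OC/C1=C/C/C(=C(/C)CO[Si](C)(C)C(C)(C)C)CC(=O)/C(C)=C\CC1
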